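Ring A of the target shares its C5–C10 edge with ring B, and C10 is also the lactone terminus. The route therefore builds the bicyclo[3.2.1]octane rings C and D first and closes rings A and B together by an intramolecular Diels–Alder reaction between a C10≡C1 alkyne on C9 and a (Z)-2-alkoxycarbonyl-1,3-diene (C2=C3–C4=C5) hung from C8 through C6; this forms C1–C2 and C5–C10 and sets C5. The resulting 1,4-diene is methylated at C4 with deconjugation, and the 1(10),2-diene is then oxidised by two hydroxyl-directed epoxidations that install the 19,10-lactone, the 1β-hydroxyl and the 2β,3β-epoxide.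

Key step: step 18

Remark on labels: carbons carry the gibberellane labels C1–C19 of the target in all intermediates; β is the face of the C15–C16 bridge, H5 and H9, and α is the face of the lactone.
Assumption: the chiral lithium amide of step 2 is taken to induce in the sense known for other 4-substituted cyclohexanones; if the sense were opposite for 2, its enantiomer would be used.

Step 1
Reactants: 1 4-(hydroxymethyl)cyclohexan-1-one
Product: 2 4-({[tert-butyl(dimethyl)silyl]oxy}methyl)cyclohexan-1-one
Conditions: TBSCl, imidazole, CH2Cl2, 0 °C to rt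
Reagents that add atoms: tert-butyl(chloro)dimethylsilane, CC(C)(C)[Si](C)(C)Cl
Why: Imidazole-promoted silylation of the primary alcohol (silyl ether formation) masks the future C10 oxygen against the amide base and the Lewis acids used later; no stereocenter is involved.

Step 2
Reactants: 2 4-({[tert-butyl(dimethyl)silyl]oxy}methyl)cyclohexan-1-one
Product: 4 tert-butyl(dimethyl){[(1R)-4-(trimethylsilyloxy)cyclohex-3-en-1-yl]methoxy}silane, via lithium enolate 3 (not isolated)
Conditions: (S,S)-bis(1-phenylethyl)amine, n-BuLi, THF, −78 °C; then TMSCl and 2, −100 °C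
Reagents that add atoms: chlorotrimethylsilane, C[Si](C)(C)Cl
Why: Asymmetric desymmetrising enolisation: the twofold-symmetric chiral lithium amide removes one of the two enantiotopic α-protons of the 4-substituted ketone and the enolate is trapped in situ as the enol silane, which should fix C9 as (R).

Step 3
Reactants: 4 tert-butyl(dimethyl){[(1R)-4-(trimethylsilyloxy)cyclohex-3-en-1-yl]methoxy}silane
Product: 5 (4R)-4-({[tert-butyl(dimethyl)silyl]oxy}methyl)cyclohex-2-en-1-one
Conditions: Pd(OAc)2 (1.05 equiv), MeCN, rt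
Reagents that add atoms: none
Why: Saegusa–Ito oxidation: transmetalation to the palladium enolate and β-hydride elimination give the enone regiospecifically without touching C9.

Step 4
Reactants: 5 (4R)-4-({[tert-butyl(dimethyl)silyl]oxy}methyl)cyclohex-2-en-1-one; 6 tert-butyl[(1-methoxyethenyl)oxy]dimethylsilane
Product: 7 methyl 2-[(1S,6R)-3-{[tert-butyl(dimethyl)silyl]oxy}-6-({[tert-butyl(dimethyl)silyl]oxy}methyl)cyclohex-2-en-1-yl]acetate (trans)
Conditions: TBSOTf (5 mol%), CH2Cl2, −78 °C
Reagents that add atoms: none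
Why: Mukaiyama–Michael addition catalysed by the silyl triflate: the ketene silyl acetal adds to C8 anti to the C9 substituent and the silyl group is passed on to the enolate oxygen, so the C13 enol silane is formed regiospecifically (the new C8 centre is erased in step 5).

Step 5
Reactants: 7 methyl 2-[(1S,6R)-3-{[tert-butyl(dimethyl)silyl]oxy}-6-({[tert-butyl(dimethyl)silyl]oxy}methyl)cyclohex-2-en-1-yl]acetate
Product: 8 methyl 2-[(6R)-6-({[tert-butyl(dimethyl)silyl]oxy}methyl)-3-oxocyclohex-1-en-1-yl]acetate
Conditions: Pd(OAc)2 (1.05 equiv), MeCN, 40 °C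
Reagents that add atoms: none
Why: Second Saegusa–Ito oxidation: the regiodefined enol silane can only eliminate the C8 hydrogen, which gives the 3,4-disubstituted enone with the C6–C5 ester arm on C8.

Step 6
Reactants: 8 methyl 2-[(6R)-6-({[tert-butyl(dimethyl)silyl]oxy}methyl)-3-oxocyclohex-1-en-1-yl]acetate; 9 tributyl(propa-1,2-dien-1-yl)stannane
Product: 10 methyl 2-[(1R,2R)-2-({[tert-butyl(dimethyl)silyl]oxy}methyl)-5-oxo-1-(prop-2-yn-1-yl)cyclohexyl]acetate
Conditions: TiCl4, CH2Cl2, −78 °C
Reagents that add atoms: none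
Why: Lewis acid-promoted conjugate propargylation (Hosomi–Sakurai-type SE2' addition of the allenylstannane): axial attack on the TiCl4-activated enone anti to the pseudoaxial C9 substituent should create quaternary C8 with the propargyl group (C15–C17) trans to C10.

Step 7
Reactants: 10 methyl 2-[(1R,2R)-2-({[tert-butyl(dimethyl)silyl]oxy}methyl)-5-oxo-1-(prop-2-yn-1-yl)cyclohexyl]acetate
Product: 11 methyl 2-[(1R,2R,5S)-2-({[tert-butyl(dimethyl)silyl]oxy}methyl)-5-hydroxy-6-methylidenebicyclo[3.2.1]octan-1-yl]acetate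
Conditions: SmI2, HMPA, t-BuOH, THF, 0 °C to rt
Reagents that add atoms: none
Why: Ketyl–alkyne reductive radical cyclisation (5-exo-dig) by divalent samarium: the C13 ketyl adds to C16 of the axial propargyl arm, the vinyl radical is reduced and protonated, and the bridge geometry allows only one configuration at C13.

Step 8
Reactants: 11 methyl 2-[(1R,2R,5S)-2-({[tert-butyl(dimethyl)silyl]oxy}methyl)-5-hydroxy-6-methylidenebicyclo[3.2.1]octan-1-yl]acetate
Product: 12 methyl 2-[(1R,2R,5S)-5-{[tert-butyl(dimethyl)silyl]oxy}-2-({[tert-butyl(dimethyl)silyl]oxy}methyl)-6-methylidenebicyclo[3.2.1]octan-1-yl]acetate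
Conditions: TBSOTf, 2,6-lutidine, CH2Cl2, 0 °C
Reagents that add atoms: tert-butyldimethylsilyl trifluoromethanesulfonate, CC(C)(C)[Si](C)(C)OS(=O)(=O)C(F)(F)F
Why: Silylation of the hindered tertiary bridgehead alcohol with the silyl triflate (silyl ether formation) removes the only hydroxyl that could later direct oxidants to the C16=C17 alkene.

Step 9
Reactants: 12 methyl 2-[(1R,2R,5S)-5-{[tert-butyl(dimethyl)silyl]oxy}-2-({[tert-butyl(dimethyl)silyl]oxy}methyl)-6-methylidenebicyclo[3.2.1]octan-1-yl]acetate
Product: 14 cis-fused δ-lactone of the C/D core (ring C8–C6H2–C5(=O)–O–C10H2–C9; 13-OTBS; 16-methylidene), via hydroxy ester 13 (not isolated)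
Conditions: camphor-10-sulfonic acid (cat.), MeOH, 0 °C; then PhMe, 80 °C
Reagents that add atoms: none
Why: Acid-catalysed methanolysis cleaves the unhindered primary silyl ether much faster than the tertiary one, and the freed C10 hydroxyl, cis to the ester arm, closes the six-membered lactone by transesterification on heating.

Step 10
Reactants: 14 cis-fused δ-lactone of the C/D core
Product: 15 corresponding lactol (C5 hemiacetal; mixture of anomers)
Conditions: i-Bu2AlH, CH2Cl2, −78 °C
Reagents that add atoms: none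
Why: Partial reduction of the lactone by the aluminium hydride stops at the lactol because the tetrahedral aluminate is stable at −78 °C.

Step 11
Reactants: 15 lactol of the C/D core
Product: 16 6-(hydroxymethyl) lactol (C7 introduced; H6 α and C7 β as in the target)
Conditions: (R)-α,α-diphenylprolinol trimethylsilyl ether (20 mol%), aq. CH2O, pH 7 phosphate buffer, PhMe, rt
Reagents that add atoms: formaldehyde, C=O
Why: Enamine-catalysed α-hydroxymethylation (organocatalytic cross-aldol reaction with formaldehyde): the open hydroxy aldehyde forms the E-enamine with the prolinol ether, whose diphenyl(silyloxy)methyl group shields one face, so that formaldehyde should add to C6 from the face that gives the target configuration under catalyst control.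

Step 12
Reactants: 16 6-(hydroxymethyl) lactol
Product: 17 6-[(triethylsilyloxy)methyl] lactol
Conditions: TESCl, imidazole, CH2Cl2, −40 °C
Reagents that add atoms: chlorotriethylsilane, CC[Si](Cl)(CC)CC
Why: Selective silylation: the primary C7 hydroxyl reacts with the silyl chloride far faster than the hindered hemiacetal hydroxyl, which keeps C5 and C10 masked together as the lactol.

Step 13
Reactants: 17 6-[(triethylsilyloxy)methyl] lactol
Product: 18 dibromoalkene alcohol (C8–C6H(CH2OTES)–C5H=C4Br2; C9–C10H2OH; 13-OTBS; 16-methylidene)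
Conditions: Ph3PCHBr2 Br, KOt-Bu, THF, rt; then 17, rt to 50 °C
Reagents that add atoms: (dibromomethyl)triphenylphosphonium bromide, BrC(Br)[P+](c1ccccc1)(c1ccccc1)c1ccccc1.[Br-]
Why: Wittig-type dibromomethylenation (first stage of the Corey–Fuchs sequence) of the aldehyde tautomer of the lactol with the preformed ylide, which tolerates the hydroxyl groups, converts C5 into C5H=C4Br2 and releases the C10 alcohol.

Step 14
Reactants: 18 dibromoalkene alcohol; 19 tributyl(ethenyl)stannane
Product: 20 (Z)-2-bromo-1,3-diene alcohol (C5H=C4(Br)–C3H=C2H2 with the vinyl group trans to C6)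
Conditions: Pd2(dba)3 (2.5 mol%), tri(2-furyl)phosphine, PhMe, 100 °C
Reagents that add atoms: none
Why: Stille coupling: zerovalent palladium inserts selectively into the less hindered C–Br bond trans to the bulky C6 substituent, and coupling with retention places the vinyl group (C3, C2) trans to C6.

Step 15
Reactants: 20 (Z)-2-bromo-1,3-diene alcohol
Product: 21 (Z)-diene ester alcohol (2-(trimethylsilyl)ethyl ester C19 on C4 and cis to C6)
Conditions: PdCl2(PPh3)2 (5 mol%), CO (1 atm), Et3N, Me3SiCH2CH2OH (excess), DMF, 70 °C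
Reagents that add atoms: carbon monoxide, [C-]#[O+]; 2-(trimethylsilyl)ethanol, C[Si](C)(C)CCO
Why: Palladium-catalysed alkoxycarbonylation of the remaining vinyl bromide (oxidative addition, CO insertion, alcoholysis by the excess external alcohol) proceeds with retention and so fixes the C19 ester cis to C6, the (Z) geometry needed in the key step.

Step 16
Reactants: 21 (Z)-diene ester alcohol
Product: 22 (Z)-diene ester aldehyde (C10 aldehyde on C9)
Conditions: DMP (1,1,1-triacetoxy-1,1-dihydro-1,2-benziodoxol-3(1H)-one), CH2Cl2, 0 °C to rt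
Reagents that add atoms: none
Why: Oxidation of the primary alcohol with the hypervalent iodine reagent (DMP oxidation) gives the aldehyde under non-basic conditions, which should leave C9 untouched.

Step 17
Reactants: 22 (Z)-diene ester aldehyde
Product: 23 dienyne (C9–C10≡C1H; C6–C5H=C4(CO2CH2CH2SiMe3)–C3H=C2H2; 7-OTES; 13-OTBS)
Conditions: dimethyl (1-diazo-2-oxopropyl)phosphonate, K2CO3, MeOH–THF, 0 °C
Reagents that add atoms: dimethyl (1-diazo-2-oxopropyl)phosphonate, COP(=O)(OC)C(=[N+]=[N-])C(C)=O
Why: Seyferth–Gilbert homologation with the Ohira–Bestmann reagent turns the aldehyde into the terminal alkyne (C10≡C1) under mild carbonate conditions, the hindered α-branched aldehyde reacting faster than it enolises.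

Step 18
Reactants: 23 dienyne
Product: 24 tetracyclic cycloadduct (rings A–D; C1=C10 and C3=C4 in ring A; 5β-H; 19-ester on C4)
Conditions: PhMe (0.005 M), 2,6-di-tert-butyl-4-methylphenol (cat.), 170 °C, sealed tube
Reagents that add atoms: none
Why: Thermal intramolecular Diels–Alder reaction, a concerted but asynchronous [4+2] cycloaddition between the electron-poor C2=C3–C4=C5 diene and the C10≡C1 alkyne with the C5–C10 bond more advanced; the closest known reaction type is the type 1 intramolecular cycloaddition of 1,3-dien-8-ynes to bicyclo[4.3.0]nonadienes. Ring A (C1, C2, C3, C4, C5, C10) is closed by the cycloaddition itself, and ring B (C5, C6, C8, C9, C10) by the fused mode that the three-atom tether C6–C8–C9 enforces, which also fixes the regiochemistry. The only new stereocenter, C5, is controlled by allylic 1,3-strain: the C4 ester is cis to C6, so H6 must lie in the diene plane, the C8 tether occupies the attacked face and the CH2OTES group the other, which translates the C6 configuration into 5β-H, while C1 and C10 stay sp2. The step needs chemoselectivity for the alkyne over the exocyclic C16=C17 alkene, which is secured because addition there would build a strained norbornane with bridgeheads C8 and C16 and a quaternary C16. It also needs the intramolecular reaction to outrun dimerisation of the 2-alkoxycarbonyl diene, which high dilution, the bulky substituent on C5 and the radical inhibitor should secure. The (Z) ester geometry puts C6 on the outside of the s-cis diene, so neither a cis-diene penalty nor a 1,5-hydrogen shift intervenes.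

Step 19
Reactants: 24 tetracyclic cycloadduct
Product: 26 4β-methyl 1(10),2-diene ester (C18 β and C19 ester α on C4), via lithium trienolate 25 (not isolated)
Conditions: LiN(i-Pr)2, THF–HMPA, −78 °C; then MeI
Reagents that add atoms: iodomethane, CI
Why: Deconjugative α-alkylation of an extended ester enolate: the amide base removes a doubly allylic C2 proton, and the trienolate is methylated at C4 on the β face, anti to the C5–C6 bond, which sets C4 and moves the double bonds to the 1(10),2-diene.

Step 20
Reactants: 26 4β-methyl 1(10),2-diene ester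
Product: 27 7-hydroxy 19-acid (C7H2OH β on C6; C19 acid α on C4; 1(10),2-diene; 13-OTBS)
Conditions: Bu4NF, THF, 0 °C
Reagents that add atoms: none
Why: Fluoride-mediated desilylation cleaves the primary triethylsilyl ether and, by attack at silicon with loss of ethene, the 2-(trimethylsilyl)ethyl ester, while the hindered tertiary bridgehead silyl ether should survive at low temperature.

Step 21
Reactants: 27 7-hydroxy 19-acid
Product: 30 target 7-alcohol as its 13-O-TBS ether (19,10-lactone; 1β-OH; 2β,3β-epoxide; C7H2OH), via epoxy acid 28 (not isolated), via hydroxy lactone 29 (not isolated)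
Conditions: VO(acac)2 (10 mol%), t-BuOOH (2.5 equiv), CH2Cl2, 0 °C to rt
Reagents that add atoms: tert-butyl hydroperoxide, CC(C)(C)OO
Why: Hydroxyl-directed vanadium-catalysed epoxidation used twice: the β C7 hydroxyl (bishomoallylic) delivers oxygen to the β face of C1=C10, the α C19 acid opens this vinyl epoxide at C10 with inversion (5-exo lactonisation) to give the 19,10-lactone and the 1β-hydroxyl, and that allylic hydroxyl then directs the second epoxidation syn to C2=C3, setting C10, C1, C2 and C3, while the silylated C13 oxygen cannot direct attack on C16=C17.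

Step 22
Reactants: 30 target 7-alcohol as its 13-O-TBS ether
Product: 31 target gibberellin 13-O-tert-butyldimethylsilyl ether
Conditions: TEMPO (2,2,6,6-tetramethylpiperidin-1-oxyl, 20 mol%), PhI(OAc)2, MeCN–H2O, rt
Reagents that add atoms: water, O
Why: Oxoammonium-mediated oxidation (TEMPO with PhI(OAc)2 in water) is selective for the primary C7 alcohol over the hindered secondary C1 alcohol and carries it through the aldehyde hydrate to the carboxylic acid.

Step 23
Reactants: 31 target gibberellin 13-O-tert-butyldimethylsilyl ether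
Product: 32 target gibberellin (1β,13-dihydroxy-2β,3β-epoxy 16-ene 19,10-lactone 7-oic acid)
Conditions: Bu4NF, THF, rt to 40 °C
Reagents that add atoms: none
Why: Fluoride desilylation of the tertiary silyl ether frees the C13 hydroxyl; the cis relation of the C1 hydroxyl and the epoxide rules out a Payne rearrangement under the basic conditions.

Compound list
1 | 4-(hydroxymethyl)cyclohexan-1-one | O=C1CCC(CO)CC1 | starting material
2 | 4-({[tert-butyl(dimethyl)silyl]oxy}methyl)cyclohexan-1-one | O=C1CCC(CO[Si](C)(C)C(C)(C)C)CC1 | intermediate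
3 | lithium (4R)-4-({[tert-butyl(dimethyl)silyl]oxy}methyl)cyclohex-1-en-1-olate | [Li]OC1=CC[C@H](CO[Si](C)(C)C(C)(C)C)CC1 | intermediate (not isolated)
4 | tert-butyl(dimethyl){[(1R)-4-(trimethylsilyloxy)cyclohex-3-en-1-yl]methoxy}silane | C[Si](C)(C)OC1=CC[C@H](CO[Si](C)(C)C(C)(C)C)CC1 | intermediate
5 | (4R)-4-({[tert-butyl(dimethyl)silyl]oxy}methyl)cyclohex-2-en-1-one | O=C1C=C[C@H](CO[Si](C)(C)C(C)(C)C)CC1 | intermediate
6 | tert-butyl[(1-methoxyethenyl)oxy]dimethylsilane | C=C(OC)O[Si](C)(C)C(C)(C)C | starting material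
7 | methyl 2-[(1S,6R)-3-{[tert-butyl(dimethyl)silyl]oxy}-6-({[tert-butyl(dimethyl)silyl]oxy}methyl)cyclohex-2-en-1-yl]acetate (trans) | COC(=O)C[C@@H]1C=C(O[Si](C)(C)C(C)(C)C)CC[C@H]1CO[Si](C)(C)C(C)(C)C | intermediate
8 | methyl 2-[(6R)-6-({[tert-butyl(dimethyl)silyl]oxy}methyl)-3-oxocyclohex-1-en-1-yl]acetate | COC(=O)CC1=CC(=O)CC[C@H]1CO[Si](C)(C)C(C)(C)C | intermediate
9 | tributyl(propa-1,2-dien-1-yl)stannane | C=C=C[Sn](CCCC)(CCCC)CCCC | starting material
10 | methyl 2-[(1R,2R)-2-({[tert-butyl(dimethyl)silyl]oxy}methyl)-5-oxo-1-(prop-2-yn-1-yl)cyclohexyl]acetate (propargyl trans to the silyloxymethyl group) | C#CC[C@]1(CC(=O)OC)CC(=O)CC[C@H]1CO[Si](C)(C)C(C)(C)C | intermediate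
11 | methyl 2-[(1R,2R,5S)-2-({[tert-butyl(dimethyl)silyl]oxy}methyl)-5-hydroxy-6-methylidenebicyclo[3.2.1]octan-1-yl]acetate | C=C1C[C@]2(CC(=O)OC)C[C@@]1(O)CC[C@H]2CO[Si](C)(C)C(C)(C)C | intermediate
12 | methyl 2-[(1R,2R,5S)-5-{[tert-butyl(dimethyl)silyl]oxy}-2-({[tert-butyl(dimethyl)silyl]oxy}methyl)-6-methylidenebicyclo[3.2.1]octan-1-yl]acetate | C=C1C[C@]2(CC(=O)OC)C[C@@]1(O[Si](C)(C)C(C)(C)C)CC[C@H]2CO[Si](C)(C)C(C)(C)C | intermediate
13 | methyl 2-[(1R,2R,5S)-5-{[tert-butyl(dimethyl)silyl]oxy}-2-(hydroxymethyl)-6-methylidenebicyclo[3.2.1]octan-1-yl]acetate | C=C1C[C@]2(CC(=O)OC)C[C@@]1(O[Si](C)(C)C(C)(C)C)CC[C@H]2CO | intermediate (not isolated)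
14 | cis-fused δ-lactone of the C/D core (C8–C6H2–C5(=O)–O–C10H2–C9; 13-OTBS; 16-methylidene) | C=C1C[C@@]23CC(=O)OC[C@@H]2CC[C@]1(O[Si](C)(C)C(C)(C)C)C3 | intermediate
15 | lactol of 14 (C5 hemiacetal, anomer mixture) | C=C1C[C@@]23CC(O)OC[C@@H]2CC[C@]1(O[Si](C)(C)C(C)(C)C)C3 | intermediate
16 | 6-(hydroxymethyl) lactol (H6 α, C7 β) | C=C1C[C@@]23[C@@H](CO)C(O)OC[C@@H]2CC[C@]1(O[Si](C)(C)C(C)(C)C)C3 | intermediate
17 | 6-[(triethylsilyloxy)methyl] lactol | C=C1C[C@@]23[C@@H](CO[Si](CC)(CC)CC)C(O)OC[C@@H]2CC[C@]1(O[Si](C)(C)C(C)(C)C)C3 | intermediate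
18 | dibromoalkene alcohol (C5H=C4Br2 on C6; C10H2OH on C9) | C=C1C[C@]2([C@@H](CO[Si](CC)(CC)CC)C=C(Br)Br)C[C@@]1(O[Si](C)(C)C(C)(C)C)CC[C@H]2CO | intermediate
19 | tributyl(ethenyl)stannane | C=C[Sn](CCCC)(CCCC)CCCC | starting material
20 | (Z)-2-bromo-1,3-diene alcohol (vinyl trans to C6) | C=C1C[C@]2([C@@H](CO[Si](CC)(CC)CC)/C=C(Br)/C=C)C[C@@]1(O[Si](C)(C)C(C)(C)C)CC[C@H]2CO | intermediate
21 | (Z)-diene ester alcohol (2-(trimethylsilyl)ethyl ester cis to C6) | C=C1C[C@]2([C@@H](CO[Si](CC)(CC)CC)/C=C(C(=O)OCC[Si](C)(C)C)/C=C)C[C@@]1(O[Si](C)(C)C(C)(C)C)CC[C@H]2CO | intermediate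
22 | (Z)-diene ester aldehyde (C10 aldehyde) | C=C1C[C@]2([C@@H](CO[Si](CC)(CC)CC)/C=C(C(=O)OCC[Si](C)(C)C)/C=C)C[C@@]1(O[Si](C)(C)C(C)(C)C)CC[C@H]2C=O | intermediate
23 | dienyne, precursor of the key step (C9–C10≡C1H; (Z)-diene ester on C6) | C=C1C[C@]2([C@@H](CO[Si](CC)(CC)CC)/C=C(C(=O)OCC[Si](C)(C)C)/C=C)C[C@@]1(O[Si](C)(C)C(C)(C)C)CC[C@H]2C#C | intermediate
24 | tetracyclic cycloadduct (C1=C10, C3=C4; 5β-H; 7-OTES; 13-OTBS; 19-ester) | C=C1C[C@]23C[C@@]1(O[Si](C)(C)C(C)(C)C)CC[C@H]2C2=CCC=C(C(=O)OCC[Si](C)(C)C)[C@H]2[C@@H]3CO[Si](CC)(CC)CC | intermediate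
25 | lithium trienolate of 24 | C=C1C[C@]23C[C@@]1(O[Si](C)(C)C(C)(C)C)CC[C@H]2C2=CC=CC(=C(O[Li])OCC[Si](C)(C)C)[C@H]2[C@@H]3CO[Si](CC)(CC)CC | intermediate (not isolated)
26 | 4β-methyl 1(10),2-diene ester (C19 ester α) | C=C1C[C@]23C[C@@]1(O[Si](C)(C)C(C)(C)C)CC[C@H]2C2=CC=C[C@@](C)(C(=O)OCC[Si](C)(C)C)[C@H]2[C@@H]3CO[Si](CC)(CC)CC | intermediate
27 | 7-hydroxy 19-acid, 1(10),2-diene, 13-OTBS | C=C1C[C@]23C[C@@]1(O[Si](C)(C)C(C)(C)C)CC[C@H]2C2=CC=C[C@@](C)(C(=O)O)[C@H]2[C@@H]3CO | intermediate
28 | 1β,10β-epoxy acid | C=C1C[C@]23C[C@@]1(O[Si](C)(C)C(C)(C)C)CC[C@H]2[C@@]12O[C@@H]1C=C[C@@](C)(C(=O)O)[C@H]2[C@@H]3CO | intermediate (not isolated)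
29 | 1β-hydroxy 19,10-lactone, 2-ene | C=C1C[C@]23C[C@@]1(O[Si](C)(C)C(C)(C)C)CC[C@H]2[C@@]12OC(=O)[C@@](C)([C@H]1[C@@H]3CO)C=C[C@H]2O | intermediate (not isolated)
30 | target 7-alcohol as its 13-O-TBS ether (1β-OH, 2β,3β-epoxide, 19,10-lactone, C7H2OH) | C=C1C[C@]23C[C@@]1(O[Si](C)(C)C(C)(C)C)CC[C@H]2[C@@]12OC(=O)[C@@](C)([C@H]1[C@@H]3CO)[C@H]1O[C@H]1[C@H]2O | intermediate
31 | target gibberellin 13-O-tert-butyldimethylsilyl ether | C=C1C[C@]23C[C@@]1(O[Si](C)(C)C(C)(C)C)CC[C@H]2[C@@]12OC(=O)[C@@](C)([C@H]1[C@@H]3C(=O)O)[C@H]1O[C@H]1[C@H]2O | intermediate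
32 | target gibberellin (1β,13-dihydroxy-2β,3β-epoxy 16-ene 19,10-lactone 7-oic acid; face labels as in the remark) | C=C1C[C@]23C[C@@]1(O)CC[C@H]2[C@@]12OC(=O)[C@@](C)([C@H]1[C@@H]3C(=O)O)[C@H]1O[C@H]1[C@H]2O | target

Total step count: 23. Longest linear sequence: 23 steps (from 1).

Steps most likely to fail

Step 18. The 2-alkoxycarbonyl diene may dimerise or polymerise before it reaches the unactivated alkyne, or facial selectivity may erode at 170 °C. The fallback changes the order so that the cycloaddition is run on the bromodiene, whose bromine serves as the allylic-strain directing group and which is less prone to self-addition. It sets out from 20: oxidation with DMP should give bromodiene aldehyde F1, Seyferth–Gilbert homologation should give bromodienyne F2, heating in toluene should give bromo cycloadduct F3, and palladium-catalysed alkoxycarbonylation of the ring vinyl bromide with CO and 2-(trimethylsilyl)ethanol comes back to the route at 24.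

Step 6. The allenylstannane may fail to add to the hindered β,β-disubstituted enone, or may be lost to protodestannylation or 1,2-addition. The fallback sets out from 8: Hosomi–Sakurai allylation with allyltrimethylsilane and TiCl4, which is reliable for quaternary centres and should show the same trans selectivity, gives allyl ketone F4; ozonolysis with PPh3 work-up gives keto aldehyde F5; Seyferth–Gilbert homologation of the aldehyde (the ketone does not react) comes back to the route at 10.

Step 11. Enamine formation from the hindered lactol may be slow, the catalyst may not override the facial bias of the substrate, or the β-hydroxy aldehyde may dehydrate. The fallback sets out from 14 and moves the carbon–carbon bond formation to the lactone stage under substrate control: LiN(i-Pr)2 followed by monomeric formaldehyde gives hydroxymethyl lactone F6 (the C6 epimers are separable and the unwanted one can be recycled by enolisation and reprotonation), and reduction with i-Bu2AlH comes back to the route at 16.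

Further compounds
F1 | step 18 | bromodiene aldehyde (C10 aldehyde; C5H=C4(Br)–C3H=C2H2 on C6) | C=C1C[C@]2([C@@H](CO[Si](CC)(CC)CC)/C=C(Br)/C=C)C[C@@]1(O[Si](C)(C)C(C)(C)C)CC[C@H]2C=O
F2 | step 18 | bromodienyne | C=C1C[C@]2([C@@H](CO[Si](CC)(CC)CC)/C=C(Br)/C=C)C[C@@]1(O[Si](C)(C)C(C)(C)C)CC[C@H]2C#C
F3 | step 18 | bromo cycloadduct (C4 bromide; C1=C10 and C3=C4; 5β-H) | C=C1C[C@]23C[C@@]1(O[Si](C)(C)C(C)(C)C)CC[C@H]2C2=CCC=C(Br)[C@H]2[C@@H]3CO[Si](CC)(CC)CC
F4 | step 6 | methyl 2-[(1R,2R)-2-({[tert-butyl(dimethyl)silyl]oxy}methyl)-5-oxo-1-(prop-2-en-1-yl)cyclohexyl]acetate | C=CC[C@]1(CC(=O)OC)CC(=O)CC[C@H]1CO[Si](C)(C)C(C)(C)C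
F5 | step 6 | methyl 2-[(1R,2R)-2-({[tert-butyl(dimethyl)silyl]oxy}methyl)-5-oxo-1-(2-oxoethyl)cyclohexyl]acetate | O=CC[C@]1(CC(=O)OC)CC(=O)CC[C@H]1CO[Si](C)(C)C(C)(C)C
F6 | step 11 | 6-(hydroxymethyl) δ-lactone of the C/D core (H6 α, C7 β) | C=C1C[C@@]23[C@@H](CO)C(=O)OC[C@@H]2CC[C@]1(O[Si](C)(C)C(C)(C)C)C3
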